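**Plan**

1. Retrosynthesis cuts the cyclopentene at the C4–C5 single bond and the C1=C2 double bond (locants of the target name: C1 bears CH2OAc, C2 the CHO, C3 the side chain). This gives a two-carbon acetoxymethyl ketone unit (C5, C1) and a three-carbon unit (C2, C3, C4). The side chain is then cut between its stereocentre and the homogeranyl CH2.
2. Enabling feature: ring C2 (α to the formyl carbon) and ring C4 stand 1,3 across the stereogenic C3. They can therefore be stored as one bond of a temporary cyclopropane whose C2 carbon carries a phosphonate and an acyl group; this ring is electrophilic at C4 (CH2) and, once opened, nucleophilic and olefinating at C2.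
3. Forward: geranyl bromide → homogeranyl iodide → anti alkylation of dimethyl (S)-malate → triol → protected 1,2-diol → cyclic sulfate → cyclopropane (steps 1–11).
4. The five-membered ring then arises in one operation (step 13). Enolate ring opening of the cyclopropane forms C4–C5, and an intramolecular Horner–Wadsworth–Emmons reaction forms C1=C2, with CH2OAc and the masked CHO (thioester) already in place. The allyl ester helper leaves by decarboxylation, and the two aldehydes are unveiled last (steps 14–17).
5. Stereochemistry: ring C3 comes from C2 of (S)-malic acid (inverted once, in the cyclopropanation); the side-chain centre comes from the anti-selective Fráter–Seebach alkylation; the E alkene comes from geranyl bromide.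

Key step: step 13

Remark: 17, 18, 24, 25 and 26 are mixtures of epimers at the one carbon that later becomes sp2 or loses its substituent; this has no consequence for the target.

**Route**

Step 1
Reactants: 1 geranyl bromide [(2E)-1-bromo-3,7-dimethylocta-2,6-diene]; 2 (chloromethyl)(dimethyl)(propan-2-yloxy)silane
Product: 4 [(3E)-4,8-dimethylnona-3,7-dien-1-yl](dimethyl)(propan-2-yloxy)silane, via Grignard reagent iPrOMe2SiCH2MgCl 3 (not isolated)
Conditions: 2, Mg, THF, 40 °C; then 1, Li2CuCl4 (cat.), THF, 0 °C
Reagents that add atoms: none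
Why: Copper-catalysed Grignard cross-coupling of the primary allylic bromide with the (alkoxysilyl)methyl Grignard reagent (a hydroxymethyl anion equivalent) should give the linear one-carbon homologue, since the other allylic terminus is fully substituted, with the E alkene retained.

Step 2
Reactants: 4
Product: 5 homogeraniol [(3E)-4,8-dimethylnona-3,7-dien-1-ol]
Conditions: 30% H2O2, KF, KHCO3, THF/MeOH, 25 °C
Reagents that add atoms: hydrogen peroxide, OO
Why: Tamao oxidation of the alkoxysilane should replace the C–Si bond by C–OH under mildly basic conditions that leave the trisubstituted alkenes untouched.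

Step 3
Reactants: 5
Product: 6 homogeranyl iodide [(3E)-1-iodo-4,8-dimethylnona-3,7-diene]
Conditions: I2, PPh3, imidazole, CH2Cl2, 0 °C
Reagents that add atoms: iodine, II
Why: Appel-type iodination converts the primary alcohol into the iodide by SN2 displacement of the oxyphosphonium group without affecting the alkenes.

Step 4
Reactants: 7 dimethyl (S)-malate [dimethyl (2S)-2-hydroxybutanedioate]; 6
Product: 8 dimethyl (2S,3R)-2-hydroxy-3-[(3E)-4,8-dimethylnona-3,7-dien-1-yl]butanedioate
Conditions: LiN(iPr)2 (2.2 equiv), THF, −78 to −20 °C; then 6, DMPU, −78 to 0 °C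
Reagents that add atoms: none
Why: Fráter–Seebach alkylation: the lithium-chelated alkoxide enolate of the malate should be alkylated anti to the carbinol substituent, which sets the new centre (3R) relative to the (2S) centre taken from malic acid and so fixes both stereocentres of the target.

Step 5
Reactants: 8
Product: 9 (2S,3S)-3-[(3E)-4,8-dimethylnona-3,7-dien-1-yl]butane-1,2,4-triol
Conditions: LiAlH4, THF, 0 to 25 °C
Reagents that add atoms: none
Why: Hydride reduction of both methyl esters should give the triol with neither stereocentre touched.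

Step 6
Reactants: 9
Product: 10 (2S,5E)-2-[(4S)-2,2-dimethyl-1,3-dioxolan-4-yl]-6,10-dimethylundeca-5,9-dien-1-ol
Conditions: 2,2-dimethoxypropane, PPTS (cat.), acetone, 25 °C
Reagents that add atoms: 2,2-dimethoxypropane, COC(C)(C)OC
Why: Acid-catalysed acetonide formation under thermodynamic control should place the acetal on the terminal 1,2-diol as the five-membered dioxolane and leave the other primary hydroxyl free.

Step 7
Reactants: 10
Product: 11 tert-butyl{[(2S,5E)-2-[(4S)-2,2-dimethyl-1,3-dioxolan-4-yl]-6,10-dimethylundeca-5,9-dien-1-yl]oxy}diphenylsilane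
Conditions: TBDPSCl, imidazole, DMF, 25 °C
Reagents that add atoms: tert-butyl(chloro)diphenylsilane, CC(C)(C)[Si](Cl)(c1ccccc1)c1ccccc1
Why: Silylation of the primary alcohol gives an acid- and base-stable silyl ether that should survive every step up to step 15.

Step 8
Reactants: 11
Product: 12 (2S,3S,6E)-3-({[tert-butyl(diphenyl)silyl]oxy}methyl)-7,11-dimethyldodeca-6,10-diene-1,2-diol
Conditions: AcOH/THF/H2O (3:1:1), 40 °C
Reagents that add atoms: none
Why: Acid-catalysed acetal hydrolysis in dilute acetic acid should free the 1,2-diol while the TBDPS ether and the trisubstituted alkenes stay intact.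

Step 9
Reactants: 12
Product: 13 (4S)-4-[(2S,5E)-1-{[tert-butyl(diphenyl)silyl]oxy}-6,10-dimethylundeca-5,9-dien-2-yl]-1,3,2-dioxathiolane 2,2-dioxide
Conditions: NaH, THF, 0 °C; then 1,1'-sulfonyldiimidazole, −20 to 25 °C
Reagents that add atoms: 1,1'-sulfonyldiimidazole, O=S(=O)(n1ccnc1)n1ccnc1
Why: Cyclic sulfate formation by two successive sulfonyl transfers to the dialkoxide; this direct route avoids the RuO4 oxidation of a cyclic sulfite, which the trisubstituted alkenes would not survive.

Step 10
Reactants: 14 (diethoxyphosphoryl)acetic acid; 15 ethanethiol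
Product: 16 S-ethyl 2-(diethoxyphosphoryl)ethanethioate
Conditions: DCC, DMAP (cat.), CH2Cl2, 0 to 25 °C
Reagents that add atoms: none
Why: Steglich thioesterification gives the phosphonate reagent whose thioester later serves as an aldehyde precursor that can be reduced in the presence of an acetate.

Step 11
Reactants: 13; 16
Product: 18 S-ethyl (2S)-2-[(2R,5E)-1-{[tert-butyl(diphenyl)silyl]oxy}-6,10-dimethylundeca-5,9-dien-2-yl]-1-(diethoxyphosphoryl)cyclopropane-1-carbothioate (mixture of epimers at C1), via ring-opened sodium alkyl sulfate 17 (not isolated)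
Conditions: 16, NaH (2.2 equiv), DME, 0 °C; then 13, 25 to 60 °C
Reagents that add atoms: none
Why: Double alkylation of an active methylene compound by a cyclic sulfate (cyclopropanation): the phosphonate carbanion opens the sulfate at the primary carbon to give 17, and after a second deprotonation a 3-exo-tet displacement of sulfate at the secondary carbon with inversion should give the (S) cyclopropane stereocentre.

Step 12
Reactants: 19 Meldrum's acid (2,2-dimethyl-1,3-dioxane-4,6-dione); 20 acetoxyacetyl chloride; 21 allyl alcohol (prop-2-en-1-ol)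
Product: 23 prop-2-en-1-yl 4-(acetyloxy)-3-oxobutanoate, via 5-(acetoxyacetyl) Meldrum's acid 22 (not isolated)
Conditions: 19, 20, pyridine, CH2Cl2, 0 °C; then 21, toluene, 80 °C
Reagents that add atoms: none
Why: C-Acylation of Meldrum's acid followed by thermal alcoholysis through the acylketene, with loss of acetone and CO2, is the standard β-keto ester synthesis and tolerates the acetate.

Step 13
Reactants: 18; 23
Product: 25 prop-2-en-1-yl (4S)-2-[(acetyloxy)methyl]-4-[(2R,5E)-1-{[tert-butyl(diphenyl)silyl]oxy}-6,10-dimethylundeca-5,9-dien-2-yl]-3-[(ethylsulfanyl)carbonyl]cyclopent-2-ene-1-carboxylate (mixture of epimers at C1), via ring-opened phosphonate carbanion sodium salt 24 (not isolated)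
Conditions: 23, NaH (1.0 equiv), THF, 0 °C; then 18, DMSO, 60 °C
Reagents that add atoms: none
Why: Proposed new method: the sodium enolate of 23 attacks the unsubstituted CH2 of the phosphonate- and thioester-activated cyclopropane 18 in an SN2 homo-Michael ring opening (new C–C single bond), and the released stabilised carbanion 24 adds to the acetoxymethyl ketone and collapses through an oxaphosphetane with loss of diethyl phosphate (intramolecular Horner–Wadsworth–Emmons reaction) to the tetrasubstituted C=C. The closest known reaction types are the cyclopentene annulation of β-keto ester enolates with 1-(alkoxycarbonyl)cyclopropylphosphonium salts (ring opening, then intramolecular Wittig reaction), the homoconjugate addition of malonate-type anions to cyclopropane-1,1-diesters, and Michael–HWE annulations of 2-phosphonoacrylates. The five-membered ring closes by 5-exo-trig attack of the carbanion on the ketone carbonyl followed by syn elimination of phosphate. No lasting stereocentre is created: the carbon bearing CO2allyl forms as an epimer mixture and loses that group in step 14, while the existing ring stereocentre keeps its (S) configuration because none of its bonds is broken and it is never α to a carbonyl. The step needs attack at CH2 and not at the substituted cyclopropane carbon (secured by the secondary, α-branched nature of that carbon), C- and not O-alkylation (soft stabilised enolate), and olefination of the ketone in preference to acylation by the ester or thioester (the α-acetoxy ketone is the most electrophilic carbonyl). Only one equivalent of base is used because 24 equilibrates by proton transfer with its β-keto ester enolate tautomer, and a second equivalent would lock the ketone as an unreactive enolate.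

Step 14
Reactants: 25
Product: 27 S-ethyl (5S)-2-[(acetyloxy)methyl]-5-[(2R,5E)-1-{[tert-butyl(diphenyl)silyl]oxy}-6,10-dimethylundeca-5,9-dien-2-yl]cyclopent-1-ene-1-carbothioate, via cyclopentenecarboxylic acid 26 (not isolated)
Conditions: Pd(PPh3)4 (3 mol %), HCO2H, Et3N, THF, 25 °C
Reagents that add atoms: none
Why: Tsuji deallylation–decarboxylation: zerovalent palladium ionises the allyl ester (far faster than the hindered tetrasubstituted allylic acetate), formate reduces the allyl ligand to propene, and the vinylogous β-keto acid 26 loses CO2 through the dienolate, which should reprotonate under Et3N to the conjugated tetrasubstituted enethioate.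

Step 15
Reactants: 27
Product: 28 S-ethyl (5S)-2-[(acetyloxy)methyl]-5-[(2R,5E)-1-hydroxy-6,10-dimethylundeca-5,9-dien-2-yl]cyclopent-1-ene-1-carbothioate
Conditions: HF·pyridine, pyridine, THF, 0 to 25 °C
Reagents that add atoms: none
Why: Fluoride-mediated desilylation with pyridine-buffered HF should leave the acetate, thioester and alkenes alone; 28 is oxidised at once to forestall lactonisation onto the thioester.

Step 16
Reactants: 28
Product: 29 S-ethyl (5S)-2-[(acetyloxy)methyl]-5-[(2R,5E)-6,10-dimethyl-1-oxoundeca-5,9-dien-2-yl]cyclopent-1-ene-1-carbothioate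
Conditions: Dess–Martin periodinane, pyridine, CH2Cl2, 0 °C
Reagents that add atoms: none
Why: Dess–Martin oxidation under buffered, non-epimerising conditions should give the α-branched aldehyde while the ring aldehyde is still masked as the thioester, so that no hydroxy-enal (lactol) is ever present.

Step 17
Reactants: 29
Product: 30 [(3S)-2-formyl-3-[(2R,5E)-6,10-dimethyl-1-oxoundeca-5,9-dien-2-yl]cyclopent-1-en-1-yl]methyl acetate (target)
Conditions: Et3SiH, 10% Pd/C, acetone, 25 °C
Reagents that add atoms: none
Why: Fukuyama reduction: palladium inserts into the C–S bond, Et3SiH delivers hydride and the acyl palladium hydride releases the enal, under neutral conditions that should preserve the acetate, the alkenes and the configuration α to the existing aldehyde.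

**Compound list**

1 | geranyl bromide, (2E)-1-bromo-3,7-dimethylocta-2,6-diene | CC(C)=CCC/C(C)=C/CBr | starting material
2 | (chloromethyl)(dimethyl)(propan-2-yloxy)silane | CC(C)O[Si](C)(C)CCl | starting material
3 | {[dimethyl(propan-2-yloxy)silyl]methyl}magnesium chloride | CC(C)O[Si](C)(C)C[Mg]Cl | intermediate
4 | [(3E)-4,8-dimethylnona-3,7-dien-1-yl](dimethyl)(propan-2-yloxy)silane | CC(C)=CCC/C(C)=C/CC[Si](C)(C)OC(C)C | intermediate
5 | homogeraniol, (3E)-4,8-dimethylnona-3,7-dien-1-ol | CC(C)=CCC/C(C)=C/CCO | intermediate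
6 | homogeranyl iodide, (3E)-1-iodo-4,8-dimethylnona-3,7-diene | CC(C)=CCC/C(C)=C/CCI | intermediate
7 | dimethyl (S)-malate, dimethyl (2S)-2-hydroxybutanedioate | COC(=O)[C@@H](O)CC(=O)OC | starting material
8 | dimethyl (2S,3R)-2-hydroxy-3-[(3E)-4,8-dimethylnona-3,7-dien-1-yl]butanedioate | COC(=O)[C@@H](O)[C@@H](CC/C=C(\C)CCC=C(C)C)C(=O)OC | intermediate
9 | (2S,3S)-3-[(3E)-4,8-dimethylnona-3,7-dien-1-yl]butane-1,2,4-triol | OC[C@@H](O)[C@@H](CC/C=C(\C)CCC=C(C)C)CO | intermediate
10 | (2S,5E)-2-[(4S)-2,2-dimethyl-1,3-dioxolan-4-yl]-6,10-dimethylundeca-5,9-dien-1-ol | CC1(C)OC[C@@H](O1)[C@@H](CC/C=C(\C)CCC=C(C)C)CO | intermediate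
11 | tert-butyl{[(2S,5E)-2-[(4S)-2,2-dimethyl-1,3-dioxolan-4-yl]-6,10-dimethylundeca-5,9-dien-1-yl]oxy}diphenylsilane | CC1(C)OC[C@@H](O1)[C@@H](CC/C=C(\C)CCC=C(C)C)CO[Si](c1ccccc1)(c1ccccc1)C(C)(C)C | intermediate
12 | (2S,3S,6E)-3-({[tert-butyl(diphenyl)silyl]oxy}methyl)-7,11-dimethyldodeca-6,10-diene-1,2-diol | OC[C@@H](O)[C@@H](CC/C=C(\C)CCC=C(C)C)CO[Si](c1ccccc1)(c1ccccc1)C(C)(C)C | intermediate
13 | (4S)-4-[(2S,5E)-1-{[tert-butyl(diphenyl)silyl]oxy}-6,10-dimethylundeca-5,9-dien-2-yl]-1,3,2-dioxathiolane 2,2-dioxide | O=S1(=O)OC[C@@H](O1)[C@@H](CC/C=C(\C)CCC=C(C)C)CO[Si](c1ccccc1)(c1ccccc1)C(C)(C)C | intermediate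
14 | (diethoxyphosphoryl)acetic acid | CCOP(=O)(OCC)CC(=O)O | starting material
15 | ethanethiol | CCS | starting material
16 | S-ethyl 2-(diethoxyphosphoryl)ethanethioate | CCOP(=O)(OCC)CC(=O)SCC | intermediate
17 | sodium (2R,3S,6E)-3-({[tert-butyl(diphenyl)silyl]oxy}methyl)-1-[1-(diethoxyphosphoryl)-2-(ethylsulfanyl)-2-oxoethyl]-7,11-dimethyldodeca-6,10-dien-2-yl sulfate | [Na+].CCOP(=O)(OCC)C(C[C@@H](OS(=O)(=O)[O-])[C@@H](CC/C=C(\C)CCC=C(C)C)CO[Si](c1ccccc1)(c1ccccc1)C(C)(C)C)C(=O)SCC | intermediate
18 | S-ethyl (2S)-2-[(2R,5E)-1-{[tert-butyl(diphenyl)silyl]oxy}-6,10-dimethylundeca-5,9-dien-2-yl]-1-(diethoxyphosphoryl)cyclopropane-1-carbothioate | CCOP(=O)(OCC)C1(C[C@H]1[C@@H](CC/C=C(\C)CCC=C(C)C)CO[Si](c2ccccc2)(c2ccccc2)C(C)(C)C)C(=O)SCC | intermediate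
19 | Meldrum's acid, 2,2-dimethyl-1,3-dioxane-4,6-dione | CC1(C)OC(=O)CC(=O)O1 | starting material
20 | acetoxyacetyl chloride | CC(=O)OCC(=O)Cl | starting material
21 | allyl alcohol, prop-2-en-1-ol | C=CCO | starting material
22 | 5-[(acetyloxy)acetyl]-2,2-dimethyl-1,3-dioxane-4,6-dione | CC(=O)OCC(=O)C1C(=O)OC(C)(C)OC1=O | intermediate
23 | prop-2-en-1-yl 4-(acetyloxy)-3-oxobutanoate | CC(=O)OCC(=O)CC(=O)OCC=C | intermediate
24 | sodium 5-carbanion of prop-2-en-1-yl (4S)-2-[(acetyloxy)acetyl]-4-[(2R,5E)-1-{[tert-butyl(diphenyl)silyl]oxy}-6,10-dimethylundeca-5,9-dien-2-yl]-5-(diethoxyphosphoryl)-6-(ethylsulfanyl)-6-oxohexanoate | [Na+].CCOP(=O)(OCC)[C-](C(=O)SCC)[C@@H](CC(C(=O)OCC=C)C(=O)COC(C)=O)[C@@H](CC/C=C(\C)CCC=C(C)C)CO[Si](c1ccccc1)(c1ccccc1)C(C)(C)C | intermediate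
25 | prop-2-en-1-yl (4S)-2-[(acetyloxy)methyl]-4-[(2R,5E)-1-{[tert-butyl(diphenyl)silyl]oxy}-6,10-dimethylundeca-5,9-dien-2-yl]-3-[(ethylsulfanyl)carbonyl]cyclopent-2-ene-1-carboxylate | C=CCOC(=O)C1C[C@@H]([C@@H](CC/C=C(\C)CCC=C(C)C)CO[Si](c2ccccc2)(c2ccccc2)C(C)(C)C)C(C(=O)SCC)=C1COC(C)=O | intermediate
26 | (4S)-2-[(acetyloxy)methyl]-4-[(2R,5E)-1-{[tert-butyl(diphenyl)silyl]oxy}-6,10-dimethylundeca-5,9-dien-2-yl]-3-[(ethylsulfanyl)carbonyl]cyclopent-2-ene-1-carboxylic acid | OC(=O)C1C[C@@H]([C@@H](CC/C=C(\C)CCC=C(C)C)CO[Si](c2ccccc2)(c2ccccc2)C(C)(C)C)C(C(=O)SCC)=C1COC(C)=O | intermediate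
27 | S-ethyl (5S)-2-[(acetyloxy)methyl]-5-[(2R,5E)-1-{[tert-butyl(diphenyl)silyl]oxy}-6,10-dimethylundeca-5,9-dien-2-yl]cyclopent-1-ene-1-carbothioate | CCSC(=O)C1=C(COC(C)=O)CC[C@H]1[C@@H](CC/C=C(\C)CCC=C(C)C)CO[Si](c2ccccc2)(c2ccccc2)C(C)(C)C | intermediate
28 | S-ethyl (5S)-2-[(acetyloxy)methyl]-5-[(2R,5E)-1-hydroxy-6,10-dimethylundeca-5,9-dien-2-yl]cyclopent-1-ene-1-carbothioate | CCSC(=O)C1=C(COC(C)=O)CC[C@H]1[C@@H](CC/C=C(\C)CCC=C(C)C)CO | intermediate
29 | S-ethyl (5S)-2-[(acetyloxy)methyl]-5-[(2R,5E)-6,10-dimethyl-1-oxoundeca-5,9-dien-2-yl]cyclopent-1-ene-1-carbothioate | CCSC(=O)C1=C(COC(C)=O)CC[C@H]1[C@@H](CC/C=C(\C)CCC=C(C)C)C=O | intermediate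
30 | [(3S)-2-formyl-3-[(2R,5E)-6,10-dimethyl-1-oxoundeca-5,9-dien-2-yl]cyclopent-1-en-1-yl]methyl acetate | CC(=O)OCC1=C(C=O)[C@H]([C@H](C=O)CC/C=C(\C)CCC=C(C)C)CC1 | target

**Step count and risks**

Total step count: 17. Longest linear sequence: 15 steps (steps 1–9, 11 and 13–17, from geranyl bromide).

Steps most likely to fail:

1. Step 13 (proposed new method). The ring opening of the phosphonate/thioester cyclopropane by the weakly nucleophilic β-keto ester enolate may be too slow at a temperature where acetate transfer or self-condensation of 23 sets in. The opened intermediate may also rest as its unreactive enolate tautomer. The fallback uses known chemistry, sets out from cyclic sulfate 13 and returns at 25. Double alkylation of Meldrum's acid 19 by 13 (NaH, DME) should give the spiro-activated cyclopropane F1. Such cyclopropanes are known to be opened at CH2 by stabilised enolates at room temperature, so the sodium enolate of 23 (THF, 25 °C, then acid) should give the 5-substituted Meldrum's acid F2. An intramolecular Knoevenagel–Doebner condensation onto the acetoxymethyl ketone (piperidinium acetate, pyridine, 60 °C), with loss of acetone and CO2, should give the cyclopentenecarboxylic acid F3. Steglich thioesterification of F3 with ethanethiol 15 (DCC, DMAP) gives 25.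

2. Step 17. Palladium may hydrogenolyse the allylic acetate or saturate or shift an alkene, or the hindered tetrasubstituted thioester may be reduced only slowly. The fallback sets out from 27 and returns at 30. Luche-type reduction of the thioester (NaBH4, CeCl3·7H2O, EtOH/THF, 0 °C) should give the allylic alcohol F4, and HF·pyridine then frees the diol F5. A double Swern oxidation ((COCl)2, DMSO, Et3N, −78 °C) converts both primary alcohols together into the dialdehyde 30, so that no hydroxy-aldehyde is exposed.

3. Step 4. SN2 attack of the malate dianion on the unactivated homoallylic iodide may be slow, and E2 elimination of the iodide to the 1,3-diene may compete. The fallback reverses the polarity, sets out from 6 and returns at 9. Iodide 6 is converted into the Grignard reagent F6 (Mg, THF). Its CuI-catalysed addition to commercial diethyl (2S,3S)-oxirane-2,3-dicarboxylate (THF, −40 °C) opens the epoxide with inversion and should give the anti diethyl ester F7. LiAlH4 reduction of F7 gives the triol 9.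

**Further compounds**

F1 | step 13 | (1S)-1-[(2R,5E)-1-{[tert-butyl(diphenyl)silyl]oxy}-6,10-dimethylundeca-5,9-dien-2-yl]-6,6-dimethyl-5,7-dioxaspiro[2.5]octane-4,8-dione | CC1(C)OC(=O)C2(C[C@H]2[C@@H](CC/C=C(\C)CCC=C(C)C)CO[Si](c3ccccc3)(c3ccccc3)C(C)(C)C)C(=O)O1
F2 | step 13 | prop-2-en-1-yl (4S)-2-[(acetyloxy)acetyl]-4-(2,2-dimethyl-4,6-dioxo-1,3-dioxan-5-yl)-4-[(2R,5E)-1-{[tert-butyl(diphenyl)silyl]oxy}-6,10-dimethylundeca-5,9-dien-2-yl]butanoate | CC1(C)OC(=O)C(C(=O)O1)[C@@H](CC(C(=O)OCC=C)C(=O)COC(C)=O)[C@@H](CC/C=C(\C)CCC=C(C)C)CO[Si](c2ccccc2)(c2ccccc2)C(C)(C)C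
F3 | step 13 | (5S)-2-[(acetyloxy)methyl]-5-[(2R,5E)-1-{[tert-butyl(diphenyl)silyl]oxy}-6,10-dimethylundeca-5,9-dien-2-yl]-3-[(prop-2-en-1-yloxy)carbonyl]cyclopent-1-ene-1-carboxylic acid | C=CCOC(=O)C1C[C@@H]([C@@H](CC/C=C(\C)CCC=C(C)C)CO[Si](c2ccccc2)(c2ccccc2)C(C)(C)C)C(C(=O)O)=C1COC(C)=O
F4 | step 17 | [(3S)-3-[(2R,5E)-1-{[tert-butyl(diphenyl)silyl]oxy}-6,10-dimethylundeca-5,9-dien-2-yl]-2-(hydroxymethyl)cyclopent-1-en-1-yl]methyl acetate | OCC1=C(COC(C)=O)CC[C@H]1[C@@H](CC/C=C(\C)CCC=C(C)C)CO[Si](c2ccccc2)(c2ccccc2)C(C)(C)C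
F5 | step 17 | [(3S)-3-[(2R,5E)-1-hydroxy-6,10-dimethylundeca-5,9-dien-2-yl]-2-(hydroxymethyl)cyclopent-1-en-1-yl]methyl acetate | OCC1=C(COC(C)=O)CC[C@H]1[C@@H](CC/C=C(\C)CCC=C(C)C)CO
F6 | step 4 | [(3E)-4,8-dimethylnona-3,7-dien-1-yl]magnesium iodide | CC(C)=CCC/C(C)=C/CC[Mg]I
F7 | step 4 | diethyl (2S,3R)-2-hydroxy-3-[(3E)-4,8-dimethylnona-3,7-dien-1-yl]butanedioate | CCOC(=O)[C@@H](O)[C@@H](CC/C=C(\C)CCC=C(C)C)C(=O)OCC
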